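The numbers of this flask were chosen freely.

Z leaves the enzyme through J, so take as the zero of your scale the flask in which every Q charged stands as J for the whole run. Decide with that scale how to charge the next run: together, or with X or D fed slowly.

common to all: Q 4.0 µM; time 15 min
- west: X 20 mM (fed, over 12 min); D 16.0 mM; all else is in the flask from the start; the feed brings no volume worth counting
- south-east: X 20 mM; D 16.0 mM (fed, over 12 min); all else is in the flask from the start; the feed brings no volume worth counting
- north-west: X 20 mM; D 16.0 mM; everything together at the start

1. the flask that comes out highest in amount of Z, in percent of the X charged, or "all alike" when all lie within 1.5 percentage points (west / south-east / north-west / all alike)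
2. Z at the end, in percent of the X charged, west
3. Z at the end, in percent of the X charged, south-east
4. Z at the end, in percent of the X charged, north-west

- Z is meant together with its Qa
- run time (west): 15 min

J gives Z at 180 /min, so over 15 min the enzyme charged can make 54.0 % of the X charged. Call this the turnover ceiling: the Z made if every Q stood as J throughout. The D charge allows 80.0 % of the X, more than the ceiling, so hold each flask against the ceiling first.

Next, reckon what share of the enzyme stands as J. Q takes up X to form E, which falls back at 15500 /min or takes up D to form J. Balance these forms at the start, before any Z exists, and J stands at 6.15 times E. For a fed flask, take the fed partner at half its charge. Multiply each share by the ceiling: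

| Flask | Share in J | Z reckoned |
|---|---|---|
| west | 51.1 % | 27.6 % |
| south-east | 47.8 % | 25.8 % |
| north-west | 64.1 % | 34.6 % |

As reckoned for the start of north-west, J holds more of the enzyme than the other forms together, which makes it the resting state at that moment. Free Z lost to G has a half-life of 72 min (that loss by itself, charges as at the start, north-west), longer than the run, so count Z as kept. In north-west X and D fall as Z forms, so read its figure in the last column as high. That column still favours north-west over either feed.

The forecast picks north-west too, with 23 % for west, 22 % for south-east and 29 % for north-west. Its north-west figure stands lower than mine. Its ground for the feeds: “either feed spends the early minutes short of one partner”.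

Now run the three flasks, whose steps are these:

    X + Q ⇌ E (K1 = 22 /M, k1 = 3.4 × 10⁵ /M/min)
    D + E ⇌ J (K2 = 1600 /M, k2 = 91000 /M/min)
    J → Q + Z (k3 = 180 /min)
    D + Q + Z → Q + G (k4 = 1.5 × 10⁵ /M²/min)
    Q + Z ⇌ Qa, settled at all times (K5 = 32 /M)

Charge X, D and Q together at the start: north-west ends highest, with Z at 28.7 % against 22.5 % in west and 21.7 % in south-east. At that end north-west still holds 70.8 % of its X. Its Z stands at 53.1 % of the ceiling. A neighbour of north-west charged with 80 mM of X has the same enzyme, so its ceiling is 13.5 % of its own X. That neighbour gives 9.70 %, which is 71.9 % of its ceiling.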